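**Numbering.** Compounds 1–33 are fixed as in the compound list after the steps. Ring A is the 2,4-dihydroxy-5-methoxy-6-methylbenzoyl unit, ring B the central orsellinoyl unit, ring C the terminal orsellinic acid. Each ring is numbered from its carboxyl carbon (C1).

## Analysis of the target

The target is a tridepside: three benzene rings joined in a row by two aryl ester bonds, ring A acyl to O4 of ring B and ring B acyl to O4 of ring C. There is no stereocenter, so the whole problem is one of regiochemistry and protecting-group economy. Ring A carries five substituents (C1 acyl, C2 OH, C4 OH, C5 OCH3, C6 CH3). Rings B and C are orsellinate units (C1 carbonyl, C2 OH, C4 O-acyl, C6 CH3), and ring C ends in a free salicylic-type acid. The sensitive groups are the two depside esters, which transesterify or cleave with base and nucleophiles, the electron-rich phenols, and the 2-hydroxybenzoic acid, which decarboxylates on heating or in strong acid. The last step must therefore be neutral. The main difficulty is to tell apart oxygens that sit in nearly the same environment: in rings B and C the O4 oxygen must be acylated while O2 stays free. The strategy rests on ring C: its C2 and C4 oxygens can come from two different fragments, so that C4 arrives as a free hydroxyl and C2 already masked, with C1 (ester) and C6 (methyl) set in the same ring-forming step.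

## Retrosynthetic reasoning

The four O–benzyl bonds of the last intermediate 32 are cut first, leading back from target 33 by hydrogenolysis. This is the only deprotection that leaves depside esters, free phenols and the salicylic acid untouched. One step further back, the C2 oxygen of ring C carries a triisopropylsilyl group (31), removed with buffered fluoride before the hydrogenolysis, while the molecule is still neutral and easy to purify.

The ester bond between the ring B carbonyl carbon and O4 of ring C is cut next, giving acid 14 (rings A and B) and phenol 29 (ring C). Cutting here puts the more hindered and more valuable acyl partner together with a ring C piece that has exactly one free hydroxyl. The forward reaction is then a plain acylation through acid chloride 30 with no selectivity question.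

Ring C of 29 is taken apart at C1–C2, C3–C4 and C4–C5 into diazo keto ester 19 and siloxyalkyne 24. This is the disconnection that carries the route. In the forward direction the ketene carbonyl of vinylketene 25 becomes the free C4 hydroxyl and the alkyne oxygen becomes the silylated C2 oxygen. The benzyl ester and the C6 methyl come in with 19. No selective protection of a resorcinol is needed, and the step is run on small, cheap pieces at the start of its branch.

Diazo keto ester 19 is cut at the bond between its ketone carbon and the diazo carbon. An aldol-type addition of benzyl diazoacetate 15 to methacrolein 16 gives alcohol 18, and oxidation gives 19. This two-step path is preferred to a direct C-acylation of 15 with an unsaturated acid chloride, where dipolar cycloaddition of the diazo group to the acrylic double bond would compete. Siloxyalkyne 24 is cut at the C–O and O–Si bonds. It comes from acetylene 20 by oxidation of its lithium salt 22 to ynolate 23 and O-silylation with triisopropylsilyl triflate 21.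

Acid 14 is traced back to aldehyde 13, and 13 is cut at the ester bond between the ring A carbonyl and O4 of ring B into acid 8 and phenol 11. The ring B carboxyl is carried as a formyl group because an aldehyde survives the acylation and is later oxidized under conditions that touch neither benzyl ethers nor the aryl ester. An ester protecting group orthogonal to benzyl is thus avoided.

Phenol 11 comes from 2,4-dihydroxy-6-methylbenzaldehyde 2, which is the formylation product of orcinol 1. The C4 hydroxyl of 2 is the more acidic and is not hydrogen-bonded to the carbonyl. It is therefore allylated first (9), the C2 hydroxyl is benzylated (10), and the allyl group is removed (11).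

Acid 8 also comes from 2. Benzylation gives 3, and its formyl group is turned into the C5 oxygen by Baeyer–Villiger oxidation (formate 4, phenol 5) and methylation (6). A second formylation, directed to the only position that is para to a benzyloxy group, gives 7, and oxidation gives 8. The first formyl group thus serves as a latent oxygen and the second as the carboxyl, and both rings A and B grow from the same early intermediate.

## Alternatives that were turned down

Alternative 1: Ring A is disconnected at C5–C6, C1–C2 and C2–C3 (Dötz benzannulation). The alkenyl Fischer carbene complex A2, (CO)5Cr=C(OMe)C(OCH2OMe)=CH2, would combine with the but-2-ynoate A3 of the ring B–ring C phenol and one carbonyl ligand to give A1. A1 is the protected target with the ring A C2 hydroxyl free and a methoxymethyl group on O4.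
- For it: one step builds the fully substituted ring A, with the methoxy group delivered by the carbene carbon and the para relation of O2 and O5 built in. On this point it is stronger than the chosen route, which spends six steps (1–6) on acid 8.
- Against it: A3 is an electron-poor alkynoate, a class that inserts sluggishly into chromium carbenes. Its two alkyne substituents (methyl and ester) are of similar size, so the regiochemistry that must put the ester next to the new hydroxyl is not secured by sterics. The α-alkoxyvinyl carbene A2 is itself an enol ether and fragile. The step uses stoichiometric zerovalent chromium on the most advanced intermediate. An extra acidic deprotection is needed at the end.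
- Comparison: alternative 1 leaves the O2/O4 problem of rings B and C to be solved by protecting-group work on the way to A3. The chosen strategy offers in its place a metal-free ring synthesis run at the start of a short branch, which solves that oxygen problem for ring C directly.

Alternative 2: Ring B is disconnected at C1–C2 and C5–C6 (Diels–Alder reaction with aromatization). The 3-aroyloxy ketene acetal diene A5, which carries ring A as an enol ester, would add to the but-2-ynoate A6 of the ring C phenol. Elimination of the methoxy group from the acetal carbon would then give A4 with the ring B hydroxyl free.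
- For it: it is the most convergent plan, joining the two halves in the ring-forming step, and the polarization of diene and alkynoate sets the ester next to the new hydroxyl. On convergence it is stronger than the chosen route, and its handling of the ring B oxygen is as elegant as the chosen handling of ring C.
- Against it: β-methyl alkynoates are slow dienophiles and need heating. The 3-acyloxy group makes A5 a weaker diene than its 3-silyloxy analogues. A5 must be made by γ-deprotonation of an O-aroylated acetoacetate, where acyl transfer from oxygen to carbon or to the base is likely. The aryl alkynoate A6 is also an activated ester and a Michael acceptor.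
- Comparison: all the risk lies at the convergence point, after rings A and C have been prepared. The chosen strategy keeps its pericyclic step on a five-carbon diazo ester and a two-carbon alkyne, where a failure costs three steps.

Alternative 3: Ring A is disconnected at C1–C6 only (biomimetic aldol aromatization). The aryl 6-methoxy-3,5,7-trioxooctanoate A8 of the protected ring B–ring C phenol would cyclize by attack of its C2 methylene on the C7 ketone and lose water to give A7.
- For it: it follows the biosynthetic logic, brings in every ring A carbon and the methoxy group in one chain, and produces ring A with both hydroxyls free. On protecting-group economy for ring A it is stronger than the chosen route.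
- Against it: the aryl ester is the best leaving group in A8. The enol oxygen at C5 can attack C1 and expel the ring B–ring C phenoxide, which gives a pyranone and destroys the depside. Other aldol and Claisen modes of the triketo chain are open. A8 must be assembled by polyanion acylation in the presence of two base-sensitive aryl esters.
- Comparison: the chosen strategy builds ring A by six ordinary aromatic steps instead, but no step puts a depside bond at risk, and its one demanding step does not involve the assembled chain.

Key step: step 15

## Route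

Remark on the chemistry: the peroxide oxidation of lithium acetylides to lithium ynolates is documented for substituted acetylides and is assumed to hold for lithium acetylide itself (step 14). The chiral intermediates 18 and 26 are racemic, and their stereocenters do not survive.

Step 1
Reactants: 1 orcinol
Product: 2 2,4-dihydroxy-6-methylbenzaldehyde
Conditions: POCl3, DMF, 0 °C→rt; then ice-water
Reagents that add atoms: N,N-dimethylformamide CN(C)C=O; water O
Why: Vilsmeier–Haack formylation; the chloroiminium ion should attack the position para to one hydroxyl, ortho to the other and next to the methyl group, as is usual for orcinol, and hydrolysis of the iminium salt releases the aldehyde.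

Step 2
Reactants: 2 2,4-dihydroxy-6-methylbenzaldehyde
Product: 3 2,4-bis(benzyloxy)-6-methylbenzaldehyde
Conditions: BnBr, K2CO3, DMF, 60 °C
Reagents that add atoms: benzyl bromide BrCc1ccccc1
Why: Williamson etherification; excess base in warm DMF also alkylates the hydrogen-bonded C2 hydroxyl.

Step 3
Reactants: 3 2,4-bis(benzyloxy)-6-methylbenzaldehyde
Product: 5 2,4-bis(benzyloxy)-6-methylphenol, via aryl formate 4 (not isolated)
Conditions: mCPBA, CH2Cl2, 0 °C→rt; then K2CO3 (cat.), MeOH, rt, under argon
Reagents that add atoms: 3-chloroperbenzoic acid OOC(=O)c1cccc(Cl)c1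
Why: Baeyer–Villiger oxidation (Dakin-type); the electron-rich, di-ortho-substituted aryl group migrates in the Criegee intermediate to give formate 4, and mild methanolysis frees the phenol, which is kept under argon because it is an oxidizable hydroquinone monoether.

Step 4
Reactants: 5 2,4-bis(benzyloxy)-6-methylphenol
Product: 6 1,5-bis(benzyloxy)-2-methoxy-3-methylbenzene
Conditions: MeI, K2CO3, acetone, reflux
Reagents that add atoms: iodomethane CI
Why: Williamson methylation of the only free hydroxyl; this fixes the future C5 methoxy group of ring A.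

Step 5
Reactants: 6 1,5-bis(benzyloxy)-2-methoxy-3-methylbenzene
Product: 7 2,4-bis(benzyloxy)-5-methoxy-6-methylbenzaldehyde
Conditions: POCl3, DMF, 0→70 °C; then water
Reagents that add atoms: N,N-dimethylformamide CN(C)C=O; water O
Why: Vilsmeier–Haack formylation; of the two open positions, C4 of 6 is para to one benzyloxy group and ortho to the other, whereas C6 lies between two benzyloxy groups, and the methoxy group is meta to both, so attack at C4 should dominate, as in the formylation of orcinol diethers.

Step 6
Reactants: 7 2,4-bis(benzyloxy)-5-methoxy-6-methylbenzaldehyde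
Product: 8 2,4-bis(benzyloxy)-5-methoxy-6-methylbenzoic acid
Conditions: NaClO2, NaH2PO4, 2-methyl-2-butene, t-BuOH/THF/H2O, rt
Reagents that add atoms: sodium chlorite [Na+].[O-]Cl=O
Why: Pinnick oxidation; chlorous acid oxidizes the hindered aldehyde without touching the benzyl ethers, and the alkene traps the hypochlorous acid that would chlorinate the electron-rich ring.

Step 7
Reactants: 2 2,4-dihydroxy-6-methylbenzaldehyde
Product: 9 4-(allyloxy)-2-hydroxy-6-methylbenzaldehyde
Conditions: allyl bromide, CsHCO3, MeCN, 60 °C
Reagents that add atoms: allyl bromide C=CCBr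
Why: Williamson O-allylation; the C4 hydroxyl, para to the formyl group, is the more acidic and is not held in the hydrogen bond to the carbonyl, so a hydrogen carbonate base should ionize and alkylate only this oxygen.

Step 8
Reactants: 9 4-(allyloxy)-2-hydroxy-6-methylbenzaldehyde
Product: 10 4-(allyloxy)-2-(benzyloxy)-6-methylbenzaldehyde
Conditions: BnBr, K2CO3, DMF, 60 °C
Reagents that add atoms: benzyl bromide BrCc1ccccc1
Why: Williamson benzylation of the remaining, hydrogen-bonded hydroxyl under the more forcing conditions of step 2.

Step 9
Reactants: 10 4-(allyloxy)-2-(benzyloxy)-6-methylbenzaldehyde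
Product: 11 2-(benzyloxy)-4-hydroxy-6-methylbenzaldehyde
Conditions: Pd(PPh3)4 (cat.), K2CO3, MeOH, rt
Reagents that add atoms: none
Why: Tsuji–Trost-type deallylation; zerovalent palladium ionizes the aryl allyl ether to a π-allyl complex and the phenoxide, methanol takes up the allyl group, and the benzyl ether and the aldehyde are not affected.

Step 10
Reactants: 8 2,4-bis(benzyloxy)-5-methoxy-6-methylbenzoic acid; 11 2-(benzyloxy)-4-hydroxy-6-methylbenzaldehyde
Product: 13 3-(benzyloxy)-4-formyl-5-methylphenyl 2,4-bis(benzyloxy)-5-methoxy-6-methylbenzoate, via acid chloride 12 (not isolated)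
Conditions: (COCl)2, DMF (cat.), CH2Cl2, 0 °C→rt, evaporate; then 11, Et3N, DMAP (cat.), CH2Cl2, 0 °C→rt
Reagents that add atoms: none
Why: Acid chloride formation followed by DMAP-catalysed acylation of the phenol; the di-ortho-substituted acid is activated as its chloride because that form couples reliably with a phenol, and 11 has only one free hydroxyl.

Step 11
Reactants: 13 3-(benzyloxy)-4-formyl-5-methylphenyl 2,4-bis(benzyloxy)-5-methoxy-6-methylbenzoate
Product: 14 2-(benzyloxy)-4-{[2,4-bis(benzyloxy)-5-methoxy-6-methylbenzoyl]oxy}-6-methylbenzoic acid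
Conditions: NaClO2, NaH2PO4, 2-methyl-2-butene, t-BuOH/THF/H2O, rt
Reagents that add atoms: sodium chlorite [Na+].[O-]Cl=O
Why: Pinnick oxidation; the buffered, weakly acidic medium leaves the hindered aryl ester and the benzyl ethers intact and unmasks the ring B carboxyl.

Step 12
Reactants: 15 benzyl diazoacetate; 16 methacrolein
Product: 18 benzyl 2-diazo-3-hydroxy-4-methylpent-4-enoate (racemic), via lithiated diazoacetate 17 (not isolated)
Conditions: LiN(i-Pr)2, THF, −78 °C; then 16, −78 °C; AcOH quench
Reagents that add atoms: none
Why: Aldol-type addition of a lithiated diazoacetate to an aldehyde; at −78 °C the hard carbanion adds to the carbonyl and not to the double bond, and the new carbinol center is racemic and is removed in step 13.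

Step 13
Reactants: 18 benzyl 2-diazo-3-hydroxy-4-methylpent-4-enoate
Product: 19 benzyl 2-diazo-4-methyl-3-oxopent-4-enoate
Conditions: IBX, DMSO, rt
Reagents that add atoms: none
Why: Hypervalent iodine oxidation of a secondary allylic alcohol; the acceptor-substituted diazo group is inert to IBX, and this oxidation of β-hydroxy-α-diazo esters to diazo keto esters is a standard operation.

Step 14
Reactants: 20 acetylene; 21 triisopropylsilyl trifluoromethanesulfonate
Product: 24 (triisopropylsilyloxy)ethyne, via lithium acetylide 22 (not isolated), via lithium ethynolate 23 (not isolated)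
Conditions: n-BuLi, THF, −78 °C; add to t-BuOOLi (from t-BuOOH and LiN(SiMe3)2), THF, −78→0 °C; then 21, −78→0 °C
Reagents that add atoms: tert-butyl hydroperoxide CC(C)(C)OO
Why: Oxidation of a lithium acetylide by a lithium alkyl peroxide: the acetylide attacks the peroxide oxygen and tert-butoxide leaves, giving the ynolate; the bulky, hard silyl triflate should then silylate on oxygen, as it does with substituted ynolates.

Step 15
Reactants: 19 benzyl 2-diazo-4-methyl-3-oxopent-4-enoate; 24 (triisopropylsilyloxy)ethyne
Product: 29 benzyl 4-hydroxy-6-methyl-2-(triisopropylsilyloxy)benzoate, via vinylketene 25 (not isolated), via cyclobutenone 26 (not isolated), via dienylketene 27 (not isolated), via cyclohexadienone 28 (not isolated)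
Conditions: hν (254 nm, quartz), 24 (excess), ClCH2CH2Cl, rt; then 80 °C
Reagents that add atoms: none
Why: Irradiation expels N2 from 19 and the isopropenyl group shifts from the ketone carbon to the diazo carbon (Wolff rearrangement; the benzyloxy group migrates far less readily), which places ring carbon C6 on C1 and gives vinylketene 25 with the ester on its α-carbon. The electron-rich alkyne 24 then adds across the ketene C=C in a (2+2) cycloaddition: its unsubstituted, nucleophilic carbon bonds to the electrophilic ketene carbonyl carbon (C3–C4) and its oxygen-bearing carbon to the ester-bearing carbon (C1–C2), giving 4-vinylcyclobutenone 26. Conrotatory 4π opening of 26 gives dienylketene 27, disrotatory 6π electrocyclization onto the isopropenyl CH2 (C4–C5) gives dienone 28, and enolization gives the arene. The closest known reaction type is the Danheiser benzannulation of vinylketenes, generated by photochemical Wolff rearrangement of unsaturated diazo ketones, with siloxyalkynes. Ring C is thus closed by a 6π electrocyclic ring closure, and the four-membered ring of 26 is only a relay. No stereocenter remains in 29; the quaternary carbon of 26 is racemic and is lost on ring opening. The step needs the (2+2) regiochemistry, which the polarization of the ynol ether secures and which puts the silyloxy group next to the ester, and it needs closure through carbon and not through the ester carbonyl oxygen, which is favoured because the opening of 26 is reversible whereas aromatization of 28 is not. The ketene carbonyl thereby ends as the free C4 hydroxyl and the alkyne oxygen as the C2 silyl ether.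

Step 16
Reactants: 14 2-(benzyloxy)-4-{[2,4-bis(benzyloxy)-5-methoxy-6-methylbenzoyl]oxy}-6-methylbenzoic acid; 29 benzyl 4-hydroxy-6-methyl-2-(triisopropylsilyloxy)benzoate
Product: 31 benzyl 4-{[2-(benzyloxy)-4-{[2,4-bis(benzyloxy)-5-methoxy-6-methylbenzoyl]oxy}-6-methylbenzoyl]oxy}-6-methyl-2-(triisopropylsilyloxy)benzoate, via acid chloride 30 (not isolated)
Conditions: (COCl)2, DMF (cat.), CH2Cl2, 0 °C→rt, evaporate; then 29, Et3N, DMAP (cat.), CH2Cl2, 0 °C→rt
Reagents that add atoms: none
Why: Acid chloride formation and DMAP-catalysed phenol acylation as in step 10; only the C4 hydroxyl of 29 is free, so the second depside bond forms without a selectivity question, and the hindered ester already present in 30 is not attacked by the amine bases.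

Step 17
Reactants: 31 benzyl 4-{[2-(benzyloxy)-4-{[2,4-bis(benzyloxy)-5-methoxy-6-methylbenzoyl]oxy}-6-methylbenzoyl]oxy}-6-methyl-2-(triisopropylsilyloxy)benzoate
Product: 32 benzyl 4-{[2-(benzyloxy)-4-{[2,4-bis(benzyloxy)-5-methoxy-6-methylbenzoyl]oxy}-6-methylbenzoyl]oxy}-2-hydroxy-6-methylbenzoate
Conditions: Bu4NF, AcOH, THF, 0 °C
Reagents that add atoms: none
Why: Fluoride-induced cleavage of the aryl silyl ether, driven by the strong Si–F bond; acetic acid protonates the phenoxide as it forms, so that no free phenoxide or fluoride attacks the depside esters.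

Step 18
Reactants: 32 benzyl 4-{[2-(benzyloxy)-4-{[2,4-bis(benzyloxy)-5-methoxy-6-methylbenzoyl]oxy}-6-methylbenzoyl]oxy}-2-hydroxy-6-methylbenzoate
Product: 33 4-{[4-{[2,4-dihydroxy-5-methoxy-6-methylbenzoyl]oxy}-2-hydroxy-6-methylbenzoyl]oxy}-2-hydroxy-6-methylbenzoic acid (target)
Conditions: H2 (1 atm), 10% Pd/C, THF/EtOAc, rt
Reagents that add atoms: none
Why: Catalytic hydrogenolysis of three benzyl ethers and one benzyl ester under neutral conditions; aryl esters, the methyl ether and the aromatic rings are not reduced, so the free tridepside acid should be obtained after filtration.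

## Compound list

1 | orcinol (5-methylbenzene-1,3-diol) | Cc1cc(O)cc(O)c1 | starting material
2 | 2,4-dihydroxy-6-methylbenzaldehyde | Cc1cc(O)cc(O)c1C=O | intermediate
3 | 2,4-bis(benzyloxy)-6-methylbenzaldehyde | Cc1cc(OCc2ccccc2)cc(OCc2ccccc2)c1C=O | intermediate
4 | 2,4-bis(benzyloxy)-6-methylphenyl formate | Cc1cc(OCc2ccccc2)cc(OCc2ccccc2)c1OC=O | intermediate
5 | 2,4-bis(benzyloxy)-6-methylphenol | Cc1cc(OCc2ccccc2)cc(OCc2ccccc2)c1O | intermediate
6 | 1,5-bis(benzyloxy)-2-methoxy-3-methylbenzene | COc1c(C)cc(OCc2ccccc2)cc1OCc1ccccc1 | intermediate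
7 | 2,4-bis(benzyloxy)-5-methoxy-6-methylbenzaldehyde | COc1c(OCc2ccccc2)cc(OCc2ccccc2)c(C=O)c1C | intermediate
8 | 2,4-bis(benzyloxy)-5-methoxy-6-methylbenzoic acid | COc1c(OCc2ccccc2)cc(OCc2ccccc2)c(C(=O)O)c1C | intermediate
9 | 4-(allyloxy)-2-hydroxy-6-methylbenzaldehyde | C=CCOc1cc(C)c(C=O)c(O)c1 | intermediate
10 | 4-(allyloxy)-2-(benzyloxy)-6-methylbenzaldehyde | C=CCOc1cc(C)c(C=O)c(OCc2ccccc2)c1 | intermediate
11 | 2-(benzyloxy)-4-hydroxy-6-methylbenzaldehyde | Cc1cc(O)cc(OCc2ccccc2)c1C=O | intermediate
12 | 2,4-bis(benzyloxy)-5-methoxy-6-methylbenzoyl chloride | COc1c(OCc2ccccc2)cc(OCc2ccccc2)c(C(=O)Cl)c1C | intermediate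
13 | 3-(benzyloxy)-4-formyl-5-methylphenyl 2,4-bis(benzyloxy)-5-methoxy-6-methylbenzoate | COc1c(OCc2ccccc2)cc(OCc2ccccc2)c(C(=O)Oc2cc(C)c(C=O)c(OCc3ccccc3)c2)c1C | intermediate
14 | 2-(benzyloxy)-4-{[2,4-bis(benzyloxy)-5-methoxy-6-methylbenzoyl]oxy}-6-methylbenzoic acid | COc1c(OCc2ccccc2)cc(OCc2ccccc2)c(C(=O)Oc2cc(C)c(C(=O)O)c(OCc3ccccc3)c2)c1C | intermediate
15 | benzyl diazoacetate | [N-]=[N+]=CC(=O)OCc1ccccc1 | starting material
16 | methacrolein | C=C(C)C=O | starting material
17 | benzyl diazo(lithio)acetate | [Li]C(=[N+]=[N-])C(=O)OCc1ccccc1 | intermediate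
18 | benzyl 2-diazo-3-hydroxy-4-methylpent-4-enoate (racemic) | C=C(C)C(O)C(=[N+]=[N-])C(=O)OCc1ccccc1 | intermediate
19 | benzyl 2-diazo-4-methyl-3-oxopent-4-enoate | C=C(C)C(=O)C(=[N+]=[N-])C(=O)OCc1ccccc1 | intermediate
20 | acetylene | C#C | starting material
21 | triisopropylsilyl trifluoromethanesulfonate | CC(C)[Si](OS(=O)(=O)C(F)(F)F)(C(C)C)C(C)C | starting material
22 | lithium acetylide | [Li]C#C | intermediate
23 | lithium ethynolate | [Li]OC#C | intermediate
24 | (triisopropylsilyloxy)ethyne | C#CO[Si](C(C)C)(C(C)C)C(C)C | intermediate
25 | benzyl 3-methyl-2-(oxomethylidene)but-3-enoate (vinylketene) | C=C(C)C(=C=O)C(=O)OCc1ccccc1 | intermediate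
26 | benzyl 4-oxo-1-(prop-1-en-2-yl)-2-(triisopropylsilyloxy)cyclobut-2-ene-1-carboxylate (racemic) | C=C(C)C1(C(=O)OCc2ccccc2)C(=O)C=C1O[Si](C(C)C)(C(C)C)C(C)C | intermediate
27 | benzyl (2Z)-5-oxo-2-(prop-1-en-2-yl)-3-(triisopropylsilyloxy)penta-2,4-dienoate (dienylketene, ketenyl group cis to isopropenyl) | O=C=C/C(O[Si](C(C)C)(C(C)C)C(C)C)=C(\C(C)=C)C(=O)OCc1ccccc1 | intermediate
28 | benzyl 2-methyl-4-oxo-6-(triisopropylsilyloxy)cyclohexa-1,5-diene-1-carboxylate | O=C1C=C(O[Si](C(C)C)(C(C)C)C(C)C)C(C(=O)OCc2ccccc2)=C(C)C1 | intermediate
29 | benzyl 4-hydroxy-6-methyl-2-(triisopropylsilyloxy)benzoate | Cc1cc(O)cc(O[Si](C(C)C)(C(C)C)C(C)C)c1C(=O)OCc1ccccc1 | intermediate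
30 | 2-(benzyloxy)-4-{[2,4-bis(benzyloxy)-5-methoxy-6-methylbenzoyl]oxy}-6-methylbenzoyl chloride | COc1c(OCc2ccccc2)cc(OCc2ccccc2)c(C(=O)Oc2cc(C)c(C(=O)Cl)c(OCc3ccccc3)c2)c1C | intermediate
31 | benzyl 4-{[2-(benzyloxy)-4-{[2,4-bis(benzyloxy)-5-methoxy-6-methylbenzoyl]oxy}-6-methylbenzoyl]oxy}-6-methyl-2-(triisopropylsilyloxy)benzoate | COc1c(OCc2ccccc2)cc(OCc2ccccc2)c(C(=O)Oc2cc(C)c(C(=O)Oc3cc(C)c(C(=O)OCc4ccccc4)c(O[Si](C(C)C)(C(C)C)C(C)C)c3)c(OCc3ccccc3)c2)c1C | intermediate
32 | benzyl 4-{[2-(benzyloxy)-4-{[2,4-bis(benzyloxy)-5-methoxy-6-methylbenzoyl]oxy}-6-methylbenzoyl]oxy}-2-hydroxy-6-methylbenzoate | COc1c(OCc2ccccc2)cc(OCc2ccccc2)c(C(=O)Oc2cc(C)c(C(=O)Oc3cc(C)c(C(=O)OCc4ccccc4)c(O)c3)c(OCc3ccccc3)c2)c1C | intermediate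
33 | 4-{[4-{[2,4-dihydroxy-5-methoxy-6-methylbenzoyl]oxy}-2-hydroxy-6-methylbenzoyl]oxy}-2-hydroxy-6-methylbenzoic acid | COc1c(O)cc(O)c(C(=O)Oc2cc(C)c(C(=O)Oc3cc(C)c(C(=O)O)c(O)c3)c(O)c2)c1C | target

## Step count and risks

Total step count: 18. Longest linear sequence: 11 steps (1, 2, 3, 4, 5, 6, 10, 11, 16, 17, 18).

**Step 15 (key step).** The vinylketene 25 carries an ester on its α-carbon and may behave as an acylketene. It may then add the alkyne through the ester carbonyl in a (4+2) mode, dimerize, or, after ring opening of 26, close through the ester oxygen to a pyranone instead of through carbon. Migration of the wrong group in the Wolff step and acylation of the product phenol by unreacted ketene are further possible losses. Fallback: the ring C piece is made classically, setting out from 10. Chlorite oxidation of 10 gives 4-(allyloxy)-2-(benzyloxy)-6-methylbenzoic acid F1. Benzylation of the carboxyl (BnBr, KHCO3, DMF) gives benzyl 4-(allyloxy)-2-(benzyloxy)-6-methylbenzoate F2. Deallylation (Pd(PPh3)4, morpholine) gives benzyl 2-(benzyloxy)-4-hydroxy-6-methylbenzoate F3. Acylation of F3 with acid chloride 30 (Et3N, DMAP) gives the fully benzylated tridepside F4, and hydrogenolysis of F4 (H2, Pd/C) comes back to the route at the target 33.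

**Step 14.** The parent lithium acetylide may disproportionate or be oxidized inefficiently, and the unsubstituted ynolate 23 may be silylated on carbon, which would lead to a silylketene instead of 24. The product is also fairly volatile. Fallback: an ynol ether made without any ynolate is used, setting out from 19. Benzyl alcohol, KH and trichloroethylene give benzyl (E)-1,2-dichloroethenyl ether F5. Two equivalents of n-BuLi at −78 °C give lithium (benzyloxy)acetylide F6, and a methanol quench gives (benzyloxy)ethyne F7, which is kept cold because benzyl ynol ethers rearrange on warming. Irradiation of 19 with F7 at room temperature, then gentle heating once F7 is consumed, should lead by way of vinylketene 25, the cyclobutenone F8, the dienylketene F9 and the dienone F10 to benzyl 2-(benzyloxy)-4-hydroxy-6-methylbenzoate F3. F3 is acylated with 30 to F4, and hydrogenolysis returns to the route at 33, with no desilylation step.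

**Step 16.** The acylation joins a di-ortho-substituted acid chloride that already contains an aryl ester to a weakly nucleophilic phenol. Slow coupling, acyl scrambling of the existing depside bond by phenoxide, and hydrolysis of 30 are the likely failures. Fallback: the order of assembly is reversed, setting out from 29. Acid F1 (from 10, as above) is esterified with 29 by carbodiimide activation (DCC, DMAP) to give benzyl 4-{[4-(allyloxy)-2-(benzyloxy)-6-methylbenzoyl]oxy}-6-methyl-2-(triisopropylsilyloxy)benzoate F11. Deallylation (Pd(PPh3)4, morpholine) gives benzyl 4-{[2-(benzyloxy)-4-hydroxy-6-methylbenzoyl]oxy}-6-methyl-2-(triisopropylsilyloxy)benzoate F12. Acylation of F12 with the smaller acid chloride 12 comes back to the route at 31.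

**Step 5.** Formylation may be poorly regioselective, with some attack at the position between the two benzyloxy groups, or benzyl ethers may be partly lost in the warm acidic medium. Fallback: the carboxyl is introduced by halogenation and metalation, setting out from 6. NBS in MeCN at 0 °C, which is strongly para-directed by alkoxy groups, gives 1,5-bis(benzyloxy)-4-bromo-2-methoxy-3-methylbenzene F13. Bromine–lithium exchange (n-BuLi, THF, −78 °C) gives [2,4-bis(benzyloxy)-5-methoxy-6-methylphenyl]lithium F14, and carboxylation with CO2 comes back to the route at 8, leaving out 7.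

## Further compounds

F1 | step 15 | 4-(allyloxy)-2-(benzyloxy)-6-methylbenzoic acid | C=CCOc1cc(C)c(C(=O)O)c(OCc2ccccc2)c1
F2 | step 15 | benzyl 4-(allyloxy)-2-(benzyloxy)-6-methylbenzoate | C=CCOc1cc(C)c(C(=O)OCc2ccccc2)c(OCc2ccccc2)c1
F3 | step 15 | benzyl 2-(benzyloxy)-4-hydroxy-6-methylbenzoate | Cc1cc(O)cc(OCc2ccccc2)c1C(=O)OCc1ccccc1
F4 | step 15 | benzyl 2-(benzyloxy)-4-{[2-(benzyloxy)-4-{[2,4-bis(benzyloxy)-5-methoxy-6-methylbenzoyl]oxy}-6-methylbenzoyl]oxy}-6-methylbenzoate | COc1c(OCc2ccccc2)cc(OCc2ccccc2)c(C(=O)Oc2cc(C)c(C(=O)Oc3cc(C)c(C(=O)OCc4ccccc4)c(OCc4ccccc4)c3)c(OCc3ccccc3)c2)c1C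
F5 | step 14 | benzyl (E)-1,2-dichloroethenyl ether | Cl/C=C(/Cl)OCc1ccccc1
F6 | step 14 | lithium (benzyloxy)acetylide | [Li]C#COCc1ccccc1
F7 | step 14 | (benzyloxy)ethyne | C#COCc1ccccc1
F8 | step 14 | benzyl 2-(benzyloxy)-4-oxo-1-(prop-1-en-2-yl)cyclobut-2-ene-1-carboxylate (racemic) | C=C(C)C1(C(=O)OCc2ccccc2)C(=O)C=C1OCc1ccccc1
F9 | step 14 | benzyl (2Z)-3-(benzyloxy)-5-oxo-2-(prop-1-en-2-yl)penta-2,4-dienoate | O=C=C/C(OCc1ccccc1)=C(\C(C)=C)C(=O)OCc1ccccc1
F10 | step 14 | benzyl 6-(benzyloxy)-2-methyl-4-oxocyclohexa-1,5-diene-1-carboxylate | O=C1C=C(OCc2ccccc2)C(C(=O)OCc2ccccc2)=C(C)C1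
F11 | step 16 | benzyl 4-{[4-(allyloxy)-2-(benzyloxy)-6-methylbenzoyl]oxy}-6-methyl-2-(triisopropylsilyloxy)benzoate | C=CCOc1cc(C)c(C(=O)Oc2cc(C)c(C(=O)OCc3ccccc3)c(O[Si](C(C)C)(C(C)C)C(C)C)c2)c(OCc2ccccc2)c1
F12 | step 16 | benzyl 4-{[2-(benzyloxy)-4-hydroxy-6-methylbenzoyl]oxy}-6-methyl-2-(triisopropylsilyloxy)benzoate | Cc1cc(O)cc(OCc2ccccc2)c1C(=O)Oc1cc(C)c(C(=O)OCc2ccccc2)c(O[Si](C(C)C)(C(C)C)C(C)C)c1
F13 | step 5 | 1,5-bis(benzyloxy)-4-bromo-2-methoxy-3-methylbenzene | COc1c(C)c(Br)c(OCc2ccccc2)cc1OCc1ccccc1
F14 | step 5 | [2,4-bis(benzyloxy)-5-methoxy-6-methylphenyl]lithium | [Li]c1c(C)c(OC)c(OCc2ccccc2)cc1OCc1ccccc1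
A1 | alternative 1 | benzyl 2-(benzyloxy)-4-{[2-(benzyloxy)-4-{[2-hydroxy-5-methoxy-4-(methoxymethoxy)-6-methylbenzoyl]oxy}-6-methylbenzoyl]oxy}-6-methylbenzoate | COCOc1cc(O)c(C(=O)Oc2cc(C)c(C(=O)Oc3cc(C)c(C(=O)OCc4ccccc4)c(OCc4ccccc4)c3)c(OCc3ccccc3)c2)c(C)c1OC
A2 | alternative 1 | pentacarbonyl[1-methoxy-2-(methoxymethoxy)prop-2-en-1-ylidene]chromium, (CO)5Cr=C(OMe)C(OCH2OMe)=CH2 | COCOC(=C)C(OC)=[Cr](=C=O)(=C=O)(=C=O)(=C=O)=C=O
A3 | alternative 1 | benzyl 2-(benzyloxy)-4-{[2-(benzyloxy)-4-(but-2-ynoyloxy)-6-methylbenzoyl]oxy}-6-methylbenzoate | CC#CC(=O)Oc1cc(C)c(C(=O)Oc2cc(C)c(C(=O)OCc3ccccc3)c(OCc3ccccc3)c2)c(OCc2ccccc2)c1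
A4 | alternative 2 | benzyl 2-(benzyloxy)-4-{[4-{[2,4-bis(benzyloxy)-5-methoxy-6-methylbenzoyl]oxy}-2-hydroxy-6-methylbenzoyl]oxy}-6-methylbenzoate | COc1c(OCc2ccccc2)cc(OCc2ccccc2)c(C(=O)Oc2cc(C)c(C(=O)Oc3cc(C)c(C(=O)OCc4ccccc4)c(OCc4ccccc4)c3)c(O)c2)c1C
A5 | alternative 2 | 4-methoxy-4-(trimethylsilyloxy)buta-1,3-dien-2-yl 2,4-bis(benzyloxy)-5-methoxy-6-methylbenzoate | C=C(OC(=O)c1c(C)c(OC)c(OCc2ccccc2)cc1OCc1ccccc1)C=C(OC)O[Si](C)(C)C
A6 | alternative 2 | benzyl 2-(benzyloxy)-4-(but-2-ynoyloxy)-6-methylbenzoate | CC#CC(=O)Oc1cc(C)c(C(=O)OCc2ccccc2)c(OCc2ccccc2)c1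
A7 | alternative 3 | benzyl 2-(benzyloxy)-4-{[2-(benzyloxy)-4-{[2,4-dihydroxy-5-methoxy-6-methylbenzoyl]oxy}-6-methylbenzoyl]oxy}-6-methylbenzoate | COc1c(O)cc(O)c(C(=O)Oc2cc(C)c(C(=O)Oc3cc(C)c(C(=O)OCc4ccccc4)c(OCc4ccccc4)c3)c(OCc3ccccc3)c2)c1C
A8 | alternative 3 | benzyl 2-(benzyloxy)-4-{[2-(benzyloxy)-4-[(6-methoxy-3,5,7-trioxooctanoyl)oxy]-6-methylbenzoyl]oxy}-6-methylbenzoate (racemic at chain C6) | CC(=O)C(OC)C(=O)CC(=O)CC(=O)Oc1cc(C)c(C(=O)Oc2cc(C)c(C(=O)OCc3ccccc3)c(OCc3ccccc3)c2)c(OCc2ccccc2)c1
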